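**Plan**
- Retrosynthesis: cut the two aryl C6–CH bonds at the bridging methine (giving 6-methylheptanal and two identical chromans), then in each chroman the O1–C8a and C4–C4a bonds of the pyran ring, and last the C8–acyl bond.
- Forward: the benzene ring is bought as 1-iodo-3,5-dimethoxybenzene. Acylation puts the isobutyryl group next to iodine, a palladium/norbornene relay builds the pyran ring (the only ring formed) in one operation, the methyl ethers are removed, and two chromans are joined through the aldehyde carbon.
- Enabling feature: in each half the pyran ring meets the benzene ring at the neighbouring carbons C4a (carrying C4) and C8a (carrying O1), and the other neighbour of C8a, C8, carries the isobutyryl group. An iodide at C8a therefore has exactly one free ortho C–H (C4a) for alkylation and is itself the site of the C–O bond.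
- Stereochemistry: none to set. The only sp3 methine carries two identical aryl groups and the target is achiral.

Key step: step 2

Remark: chroman numbering (O1, C2, C3, C4, C4a, C5 to C8, C8a) is used for the ring atoms of compounds 3 to 12, and 6-methylheptanal is taken to be purchasable.

**Route**

Step 1
Reactants: 1 1-iodo-3,5-dimethoxybenzene; 2 isobutyryl chloride
Product: 3 1-(2-iodo-4,6-dimethoxyphenyl)-2-methylpropan-1-one
Conditions: AlCl3 (1.1 equiv), CH2Cl2, −20 → 0 °C; ice/aq. HCl work-up
Reagents that add atoms: none
Why: Friedel–Crafts acylation, in which the acylium ion should attack the carbon of 1 that is para to one methoxy group and ortho to the other (the site favoured in acylation and formylation of 3,5-dimethoxyhalobenzenes), while iodine, meta to both donors, is not activated for ipso attack and the low temperature limits AlCl3-induced ether cleavage.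

Step 2
Reactants: 3 1-(2-iodo-4,6-dimethoxyphenyl)-2-methylpropan-1-one; 4 4-bromo-2-methylbutan-2-ol
Product: 6 1-(5,7-dimethoxy-2,2-dimethylchroman-8-yl)-2-methylpropan-1-one, via arylpalladium bromide 5 (not isolated)
Conditions: Pd(OAc)2 (10 mol%), XPhos (2-dicyclohexylphosphino-2',4',6'-triisopropylbiphenyl, 20 mol%), norbornene (1.0 equiv), Cs2CO3 (3 equiv), 4 (2.5 equiv), 1,4-dioxane, 100 °C
Reagents that add atoms: none
Why: Proposed new method: zerovalent palladium inserts into the C8a–I bond of 3, norbornene inserts, and carbonate-assisted C–H palladation at C4a gives a divalent five-membered palladacycle that adds the primary C–Br bond of 4 to reach tetravalent palladium and reductively eliminates to form C4–C4a. With both carbons next to C8a now substituted, norbornene is expelled by beta-carbon elimination to leave divalent arylpalladium bromide 5, whose tethered tertiary alkoxide replaces bromide and closes the pyran ring by C–O reductive elimination at the ipso carbon (O1–C8a) from a seven-membered aryl(alkoxo)palladium chelate. The closest known reaction type is the Catellani ortho-alkylation ended at the ipso carbon by a tethered heteroatom (bromoalkylamines to tetrahydroquinolines, epoxides to 2,3-dihydrobenzofurans), and the ring-closing event on its own matches the known palladium-catalysed cyclisation of 2-haloaryl tertiary alcohols to 2,2-dimethylchromans; a tertiary alcohol ending the relay to give a chroman is the untested part. No stereocentre is created. The selectivity required is site selectivity, and the substrate fixes it: iodine marks C8a, the isobutyryl group on C8 blocks one ortho position and acts as the ortho substituent that forces norbornene out after a single alkylation, so the only C–H open to the relay is C4a. The order alkylation before etherification is secured because a hindered tertiary alcohol does not couple intermolecularly with arylpalladium at a useful rate and its alkoxide has no hydrogen on the carbinol carbon, which rules out beta-hydride elimination.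

Step 3
Reactants: 6 1-(5,7-dimethoxy-2,2-dimethylchroman-8-yl)-2-methylpropan-1-one
Product: 8 1-(5,7-dihydroxy-2,2-dimethylchroman-8-yl)-2-methylpropan-1-one, via bis(dibromoboryl) ether 7 (not isolated)
Conditions: BBr3 (3.5 equiv), CH2Cl2, −78 → 0 °C; cold water quench
Reagents that add atoms: none
Why: Lewis-acid cleavage of aryl methyl ethers, in which BBr3 binds each methoxy oxygen (the C7 one helped by chelation to the ketone) and bromide removes the methyl group by SN2 attack, whereas the tertiary O1–C2 bond has no SN2 pathway and should survive at or below 0 °C with a cold quench.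

Step 4
Reactants: 8 1-(5,7-dihydroxy-2,2-dimethylchroman-8-yl)-2-methylpropan-1-one (2.1 equiv); 9 6-methylheptanal (1.0 equiv)
Product: 12 6,6'-(6-methylheptane-1,1-diyl)bis(8-isobutyryl-2,2-dimethylchroman-5,7-diol), via benzylic carbinol 10 (not isolated), via ortho-quinone methide 11 (not isolated)
Conditions: p-TsOH·H2O (10 mol%), AcOH, rt
Reagents that add atoms: none
Why: Acid-catalysed hydroxyalkylation followed by Friedel–Crafts alkylation (the condensation that links resorcinol rings with aliphatic aldehydes in resorcinarene synthesis), in which C6 of 8, the only free ring carbon and flanked by two hydroxyl groups, adds to the protonated aldehyde, carbinol 10 loses water to ortho-quinone methide 11, and a second molecule of 8 adds through C6 to give a methine that bears two identical aryl groups and is therefore not a stereocentre.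

**Compound list**

1 | 1-iodo-3,5-dimethoxybenzene | COc1cc(I)cc(OC)c1 | starting material
2 | isobutyryl chloride (2-methylpropanoyl chloride) | CC(C)C(Cl)=O | starting material
3 | 1-(2-iodo-4,6-dimethoxyphenyl)-2-methylpropan-1-one | CC(C)C(=O)c1c(I)cc(OC)cc1OC | intermediate
4 | 4-bromo-2-methylbutan-2-ol | CC(C)(O)CCBr | starting material
5 | [2-(3-hydroxy-3-methylbutyl)-6-isobutyryl-3,5-dimethoxyphenyl]palladium bromide (divalent palladium, phosphine ligand not drawn; formed in the flask, not isolated) | CC(C)C(=O)c1c([Pd]Br)c(CCC(C)(C)O)c(OC)cc1OC | intermediate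
6 | 1-(5,7-dimethoxy-2,2-dimethylchroman-8-yl)-2-methylpropan-1-one (8-isobutyryl-5,7-dimethoxy-2,2-dimethylchroman) | COc1cc(OC)c2c(c1C(=O)C(C)C)OC(C)(C)CC2 | intermediate
7 | 1-[5,7-bis(dibromoboryloxy)-2,2-dimethylchroman-8-yl]-2-methylpropan-1-one (formed in the flask, not isolated) | CC(C)C(=O)c1c(OB(Br)Br)cc(OB(Br)Br)c2CCC(C)(C)Oc12 | intermediate
8 | 1-(5,7-dihydroxy-2,2-dimethylchroman-8-yl)-2-methylpropan-1-one | CC(C)C(=O)c1c(O)cc(O)c2CCC(C)(C)Oc12 | intermediate
9 | 6-methylheptanal | CC(C)CCCCC=O | starting material
10 | 1-[5,7-dihydroxy-6-(1-hydroxy-6-methylheptyl)-2,2-dimethylchroman-8-yl]-2-methylpropan-1-one (racemic; formed in the flask, not isolated) | CC(C)CCCCC(O)c1c(O)c2CCC(C)(C)Oc2c(C(=O)C(C)C)c1O | intermediate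
11 | 5-hydroxy-8-isobutyryl-2,2-dimethyl-6-(6-methylheptylidene)-3,4-dihydro-2H-chromen-7(6H)-one (ortho-quinone methide, alkene geometry undefined; formed in the flask, not isolated) | CC(C)CCCCC=C1C(=O)C(C(=O)C(C)C)=C2OC(C)(C)CCC2=C1O | intermediate
12 | 6,6'-(6-methylheptane-1,1-diyl)bis(8-isobutyryl-2,2-dimethylchroman-5,7-diol), CNP0275635.0 (achiral) | CC(C)CCCCC(c1c(O)c2c(c(C(=O)C(C)C)c1O)OC(C)(C)CC2)c1c(O)c2c(c(C(=O)C(C)C)c1O)OC(C)(C)CC2 | target

**Step count and risks**

Total step count: 4. Longest linear sequence: 4 steps (1 → 3 → 6 → 8 → 12).

Steps most likely to fail: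

1. Step 2 (proposed new method). What may go wrong:
   - Palladation or alkylation at C4a may be slowed by crowding from the neighbouring C5 methoxy group.
   - The relay may then end early, by ipso reduction or by norbornene incorporation, before the alkoxide closes the ring.
   - Base may consume 4 by oxetane formation or elimination.

   Fallback (known chemistry only), setting out from 3 and returning at 6. Palladium-catalysed hydroxylation of the aryl iodide (Pd2(dba)3, 2-di-tert-butylphosphino-2',4',6'-triisopropylbiphenyl, KOH, dioxane/H2O, 100 °C) should give 1-(2-hydroxy-4,6-dimethoxyphenyl)-2-methylpropan-1-one F1. O-Alkylation with 3-chloro-3-methylbut-1-yne (DBU, CuCl2 cat., MeCN, 0 °C) should give 1-[2,4-dimethoxy-6-(2-methylbut-3-yn-2-yloxy)phenyl]-2-methylpropan-1-one F2. Heating (N,N-diethylaniline, about 180 °C) should trigger aromatic Claisen rearrangement, hydrogen shift and oxa-electrocyclisation onto the only free ortho carbon, giving 1-(5,7-dimethoxy-2,2-dimethyl-2H-chromen-8-yl)-2-methylpropan-1-one F3. Hydrogenation of the C3–C4 alkene (H2, Pd/C, EtOAc, rt) would deliver 6.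

2. Step 3. What may go wrong:
   - The tertiary O1–C2 bond may ionise under the Lewis acid, so the pyran ring opens and recloses on the C5 oxygen (migration to the 6-acyl isomer) or is lost as bromide or alkene.
   - Cleavage of the C5 methyl ether may be incomplete.

   Fallback: change the phenol protection so that the last unmasking is acid-free, setting out from 3 and returning at 8. BBr3 (CH2Cl2, −78 °C → rt) on 3, where no pyran ring is yet present, should give 1-(2,4-dihydroxy-6-iodophenyl)-2-methylpropan-1-one F4. Benzylation (BnBr, K2CO3, DMF, 60 °C) should give 1-[2,4-bis(benzyloxy)-6-iodophenyl]-2-methylpropan-1-one F5. The annulation of step 2 with 4 should give 1-[5,7-bis(benzyloxy)-2,2-dimethylchroman-8-yl]-2-methylpropan-1-one F6; this fallback is only needed once step 2 has already been shown to work on 3. Hydrogenolysis (H2, Pd/C, EtOAc, rt) would release 8.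

3. Step 1. What may go wrong:
   - Acylation may occur at the carbon between the two methoxy groups.
   - AlCl3 may remove the methyl ether next to the new ketone.

   Fallback: build the ketone by formylation, addition and oxidation, setting out from 1 and returning at 3. Vilsmeier–Haack formylation (POCl3, DMF, 0 → 80 °C; aq. NaOAc), whose bulky and weak electrophile is strongly para-directed and needs no Lewis acid, should give 2-iodo-4,6-dimethoxybenzaldehyde F7. Addition of i-PrMgCl with CeCl3 (THF, −78 °C), cold enough to outrun iodine–magnesium exchange and carbonyl reduction, should give racemic 1-(2-iodo-4,6-dimethoxyphenyl)-2-methylpropan-1-ol F8. Dess–Martin periodinane (CH2Cl2, rt) would oxidise F8 to 3.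

Further compounds
F1 | step 2 | 1-(2-hydroxy-4,6-dimethoxyphenyl)-2-methylpropan-1-one | CC(C)C(=O)c1c(O)cc(OC)cc1OC
F2 | step 2 | 1-[2,4-dimethoxy-6-(2-methylbut-3-yn-2-yloxy)phenyl]-2-methylpropan-1-one | CC(C)C(=O)c1c(OC(C)(C)C#C)cc(OC)cc1OC
F3 | step 2 | 1-(5,7-dimethoxy-2,2-dimethyl-2H-chromen-8-yl)-2-methylpropan-1-one | CC(C)C(=O)c1c(OC)cc(OC)c2C=CC(C)(C)Oc12
F4 | step 3 | 1-(2,4-dihydroxy-6-iodophenyl)-2-methylpropan-1-one | CC(C)C(=O)c1c(I)cc(O)cc1O
F5 | step 3 | 1-[2,4-bis(benzyloxy)-6-iodophenyl]-2-methylpropan-1-one | CC(C)C(=O)c1c(I)cc(OCc2ccccc2)cc1OCc1ccccc1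
F6 | step 3 | 1-[5,7-bis(benzyloxy)-2,2-dimethylchroman-8-yl]-2-methylpropan-1-one | CC(C)C(=O)c1c(OCc2ccccc2)cc(OCc2ccccc2)c2CCC(C)(C)Oc12
F7 | step 1 | 2-iodo-4,6-dimethoxybenzaldehyde | COc1cc(I)c(C=O)c(OC)c1
F8 | step 1 | 1-(2-iodo-4,6-dimethoxyphenyl)-2-methylpropan-1-ol (racemic) | CC(C)C(O)c1c(I)cc(OC)cc1OC
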